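## Analysis of the target

The target is built from two isoflavan units joined through one benzene ring. The upper unit is a 7-hydroxychroman (benzo ring A, pyran ring B with O1, C2, C3, C4) that carries the 2-hydroxy-4,5-dimethoxyphenyl ring C on C3. The lower unit is a second 7-hydroxychroman (pyran ring E with C2', C3', C4', benzo ring F). The central ring D is at once the 4-aryl group of the upper unit and the 3-aryl group of the lower one. Ring D is 1,2,3,5-tetrasubstituted: D1 is bonded to C4, D2 carries OMe, D4 carries OH and D6 is bonded to C3', so two bulky secondary carbon substituents sit on adjacent ring atoms. There are three stereocentres: C3 (R) and C4 (S) are contiguous with the two aryl groups trans, whereas C3' (R) lies beyond the D1–D6 edge and cannot be relayed from ring B. The four free phenols make rings A, D and F oxidisable, resorcinol-type nucleophiles, the doubly benzylic C4–D1 bond can ionise in strong acid, and the ring C hydroxyl can recapture a C4 cation as a pterocarpan. The difficulty is regiochemical as much as stereochemical: on a preformed lower isoflavan, ring D offers three activated CH positions (D1, D3, D5) and ring F two more, D1 being the most hindered, and the two ring D oxygens cannot be told apart on a symmetrical resorcinol. The route uses exactly this oxygen pattern of ring D, OMe at D2 ortho and OH at D4 para to D1, with D1 and D6 adjacent: it is the pattern in which an alkynyl ketone and a 1,1-dimethoxy-3-silyloxybutadiene combine, so ring D is built from open-chain precursors and never substituted.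

## Retrosynthetic reasoning

Target 26 is traced back to its tribenzyl ether 25 (hydrogenolysis as the last step) and 25 to lactol 24 by ionic reduction at C2. Neither operation touches a stereocentre, and the benzyl groups are the only protecting groups carried to the end.

Ring B of 24 is cut at C3–C4 and O1–C2. This leads back to carbinol 18, which ionises to quinone methide 23, and to arylacetaldehyde 22. These bonds are chosen over C4–D1 because the C4–D1 bond then exists before ring B does, so no electrophilic substitution on ring D is needed. The forward step has to add the enamine of 22 to the exocyclic carbon of 23 from one face and close the hemiacetal. That sets C3 and C4 together, trans, under control of an amine catalyst.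

Carbinol 18 comes from diaryl ketone 17 by hydride reduction, and 17 from chromene 16 by asymmetric hydrogenation of the C3'=C4' bond, which sets C3'. The ketone at the future C4 and the alkene in ring E are simply what the ring D construction leaves behind.

The key disconnection cuts ring D of 16 at D1–D2 and D5–D6, giving ynone 8 and diene 13. The two alkyne carbons become D1 and D6, so the two adjacent carbon substituents are in place by construction. The ketone that activates the alkyne becomes C4. The acetal carbon of 13 becomes D2 with its OMe, and the silyloxy carbon becomes D4 with a free OH. One operation therefore fixes the position of the crowded C4–D1 bond, the adjacency of the two arms and the differentiation of the two oxygens. Its precursor 8 is a linear ynone with no stereocentre, and its product 16 already holds rings A, D, E and F and every carbon of the target except the three that come with 22.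

Ynone 8 is cut at the bond between the carbonyl carbon and the alkyne, giving propargylic alcohol 7 and then dibromoalkene 4 plus aldehyde 5. Compound 4 comes from chromene aldehyde 3, made from salicylaldehyde 1 and acrolein 2; 5 is the protected form of the same aldehyde 1. Both benzo rings A and F thus come from one commercial compound.

Diene 13 is made from enone 11, itself from ketene acetal 9 and acid chloride 10. Aldehyde 22 is the one-carbon homologue of 20, the benzyl ether of commercial aldehyde 19.

## Alternatives that were turned down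

Alternative 1: the textbook, biomimetic disconnection of the C4–D1 bond. Forward key step: acid-promoted opening of pterocarpan A1 (C3 already set, ring C oxygen as leaving group) to the C4 cation and Friedel–Crafts capture by the lower isoflavan A2 anti to ring C. This would give the trans arrangement and free the ring C hydroxyl in one step. It was turned down because A2 offers five activated CH positions: D1 (para to OH but flanked by OMe and the chromanyl group), D3 and D5 on ring D, and two more on ring F. A bulky secondary cation favours the less hindered ones and nothing in the substrate directs it to D1. A1 and A2 each still need their own asymmetric synthesis of about five steps, so the most valuable material would be committed to an unselective last C–C bond formation.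

Alternative 2: disconnection of D1–C(carbonyl) and D6–C3' together by aryne σ-insertion. Forward key step: the 3-methoxy-5-benzyloxy aryne released from silyl triflate A3 inserts into the exocyclic C–C(=O) bond of 1,3-diketone A4 to give A5 (C3' attacks the aryne carbon meta to OMe, the aroyl group moves to the carbon ortho to OMe). It was turned down for three reasons. A3 is unsymmetrical, and its regiodefined preparation costs at least four steps. The aryl anion can add to either carbonyl of A4, and attack on the ring ketone expands the chromanone instead of transferring the acyl group. A5 carries a carbonyl group at C4' next to the ring D aroyl group; removing that oxygen later would pass through a C4' cation that the neighbouring carbonyl oxygen can trap as a six-membered oxocarbenium ion.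

Alternative 3: disconnection of C4–D1 by conjugate addition. Forward key step: rhodium-catalysed asymmetric 1,4-addition of arylboronic acid A7 to 3-arylcoumarin A6 (C4 set by the catalyst), equilibration of the α-aryl lactone to trans, then lactone reduction and cyclodehydration to ring B. It was turned down because A7 is a 2,6-disubstituted arylboronic acid and A6 a trisubstituted α-aryl acceptor: transmetalation and insertion are both slowed, and protodeboronation should win. A7 also needs the same regioselective functionalisation of D1 that defeats Alternative 1, and the lactone-to-chroman conversion adds two steps.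

Key step: step 8

Assumption: the face selectivities in steps 9 and 13 are taken from the accepted quadrant and enamine-shielding models; should either sense be the opposite, the mirror-image catalyst is used and nothing else changes.

## Route

Step 1
Reactants: 1 4-(benzyloxy)-2-hydroxybenzaldehyde; 2 acrolein
Product: 3 7-(benzyloxy)-2H-chromene-3-carbaldehyde
Conditions: K2CO3, 1,4-dioxane, reflux
Reagents that add atoms: none
Why: Oxa-Michael addition of the phenoxide to acrolein and intramolecular aldol condensation onto the aryl aldehyde, the standard annulation of salicylaldehydes to 2H-chromene-3-carbaldehydes; the benzyloxy group ends up at C7' of ring F.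

Step 2
Reactants: 3 7-(benzyloxy)-2H-chromene-3-carbaldehyde
Product: 4 7-(benzyloxy)-3-(2,2-dibromoethenyl)-2H-chromene
Conditions: CBr4, PPh3, CH2Cl2, 0 °C
Reagents that add atoms: carbon tetrabromide, BrC(Br)(Br)Br
Why: Corey–Fuchs dibromo-olefination of the enal; the aldehyde carbon becomes the future ring atom D6 and the CBr2 carbon the future D1.

Step 3
Reactants: 1 4-(benzyloxy)-2-hydroxybenzaldehyde
Product: 5 4-(benzyloxy)-2-(methoxymethoxy)benzaldehyde
Conditions: MOMCl, K2CO3, acetone, rt
Reagents that add atoms: chloromethyl methyl ether, COCCl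
Why: Williamson-type O-alkylation of the phenol; the acetal ether masks the acidic OH, which would protonate acetylide 6 and diene 13, and is lost later under mild acid with assistance from the ortho carbonyl group.

Step 4
Reactants: 4 7-(benzyloxy)-3-(2,2-dibromoethenyl)-2H-chromene; 5 4-(benzyloxy)-2-(methoxymethoxy)benzaldehyde
Product: 7 1-[4-(benzyloxy)-2-(methoxymethoxy)phenyl]-3-[7-(benzyloxy)-2H-chromen-3-yl]prop-2-yn-1-ol (racemic), via lithium acetylide 6 (not isolated)
Conditions: n-BuLi (2.1 equiv), THF, −78 °C; then 5, −78 to 0 °C; then H2O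
Reagents that add atoms: none
Why: Bromine–lithium exchange, Fritsch–Buttenberg–Wiechell rearrangement and deprotonation give 6 (second stage of the Corey–Fuchs sequence), which adds to the aldehyde of 5; the racemic carbinol centre is removed by the oxidation in step 5.

Step 5
Reactants: 7 1-[4-(benzyloxy)-2-(methoxymethoxy)phenyl]-3-[7-(benzyloxy)-2H-chromen-3-yl]prop-2-yn-1-ol
Product: 8 1-[4-(benzyloxy)-2-(methoxymethoxy)phenyl]-3-[7-(benzyloxy)-2H-chromen-3-yl]prop-2-yn-1-one
Conditions: MnO2, CH2Cl2, rt
Reagents that add atoms: none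
Why: Selective MnO2 oxidation of a doubly activated (propargylic and benzylic) alcohol to the alkynyl ketone; the chromene and the ethers are not affected.

Step 6
Reactants: 9 1,1-dimethoxyethene; 10 acetyl chloride
Product: 11 4,4-dimethoxybut-3-en-2-one
Conditions: Et3N, Et2O, 0 °C to rt
Reagents that add atoms: none
Why: C-Acylation of the nucleophilic ketene acetal by the acid chloride; the amine removes the α-proton of the oxocarbenium intermediate and gives the push–pull enone and not the β-keto ester.

Step 7
Reactants: 11 4,4-dimethoxybut-3-en-2-one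
Product: 13 [(4,4-dimethoxybuta-1,3-dien-2-yl)oxy]trimethylsilane, via lithium dienolate 12 (not isolated)
Conditions: LiN(iPr)2, THF, −78 °C; then TMSCl
Reagents that add atoms: chlorotrimethylsilane, C[Si](C)(C)Cl
Why: Kinetic deprotonation of the methyl ketone and O-silylation of dienolate 12 (silyl enol ether formation); the moisture-sensitive diene is distilled and used at once.

Step 8
Reactants: 8 1-[4-(benzyloxy)-2-(methoxymethoxy)phenyl]-3-[7-(benzyloxy)-2H-chromen-3-yl]prop-2-yn-1-one; 13 [(4,4-dimethoxybuta-1,3-dien-2-yl)oxy]trimethylsilane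
Product: 16 [4-(benzyloxy)-2-hydroxyphenyl]{2-[7-(benzyloxy)-2H-chromen-3-yl]-4-hydroxy-6-methoxyphenyl}methanone, via cyclohexadiene cycloadduct 14 (not isolated), via aryl silyl ether 15 (not isolated)
Conditions: toluene, 90 °C; then 2 M HCl, THF, 40 °C
Reagents that add atoms: none
Why: Thermal Diels–Alder reaction of an alkynyl ketone with an electron-rich 1,1-dialkoxy-3-silyloxy diene, followed by aromatisation; the closest known reaction type is the benzannulation of alkynoates and alkynyl ketones with this diene class to 2-substituted 4-hydroxy-6-methoxybenzoyl compounds. Ring D is closed by an intermolecular [4+2] cycloaddition that forms D1–D2 and D5–D6, and cycloadduct 14 aromatises to 15 by 1,4-elimination of methanol. No stereocentre is formed. The selectivity needed is regiochemical: the nucleophilic CH2 terminus of 13 must bond to the alkyne carbon β to the ketone, which carries the chromene, and the acetal carbon to the α carbon. The polarisation of the ynone secures this; it places OMe at D2 next to the aroyl-bearing D1 and the silyloxy group at D4 para to it, so the two oxygens emerge already differentiated. The chromene double bond is electron-rich and should not compete as a dienophile. Dilute acid then cleaves the aryl silyl ether and the methoxymethyl ether, the latter assisted by the ortho carbonyl group, and the product is held as the hydrogen-bonded 2-hydroxybenzophenone. 3-Aryl-2H-chromenes are themselves made by acid-catalysed dehydration and should tolerate this work-up.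

Step 9
Reactants: 16 [4-(benzyloxy)-2-hydroxyphenyl]{2-[7-(benzyloxy)-2H-chromen-3-yl]-4-hydroxy-6-methoxyphenyl}methanone
Product: 17 [4-(benzyloxy)-2-hydroxyphenyl]{2-[(3R)-7-(benzyloxy)-3,4-dihydro-2H-chromen-3-yl]-4-hydroxy-6-methoxyphenyl}methanone
Conditions: [Ir(cod)((S)-tBu-PHOX)][B(3,5-(CF3)2C6H3)4] (2 mol %), H2 (50 bar), CH2Cl2, rt
Reagents that add atoms: none
Why: Asymmetric hydrogenation of a trisubstituted cyclic styrene-type alkene by a cationic iridium phosphinooxazoline catalyst, the reaction type established for 3-aryl-2H-chromenes; the chiral ligand decides the alkene face and sets C3' as R, and the homogeneous catalyst leaves the ketone and the benzyl ethers alone.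

Step 10
Reactants: 17 [4-(benzyloxy)-2-hydroxyphenyl]{2-[(3R)-7-(benzyloxy)-3,4-dihydro-2H-chromen-3-yl]-4-hydroxy-6-methoxyphenyl}methanone
Product: 18 5-(benzyloxy)-2-[{2-[(3R)-7-(benzyloxy)-3,4-dihydro-2H-chromen-3-yl]-4-hydroxy-6-methoxyphenyl}(hydroxy)methyl]phenol (both carbinol epimers)
Conditions: LiAlH4, THF, 0 °C; aq. potassium sodium tartrate
Reagents that add atoms: none
Why: Hydride reduction of the diaryl ketone; the ortho phenoxide is bound to aluminium and delivers hydride intramolecularly to the hindered carbonyl group at low temperature. The carbinol centre is not controlled because it is planarised in step 13.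

Step 11
Reactants: 19 2-hydroxy-4,5-dimethoxybenzaldehyde
Product: 20 2-(benzyloxy)-4,5-dimethoxybenzaldehyde
Conditions: BnBr, K2CO3, DMF, rt
Reagents that add atoms: benzyl bromide, BrCc1ccccc1
Why: Williamson etherification; the benzyl ether keeps the ring C hydroxyl from forming a five-membered lactol with the aldehyde of 22 and is removed in the last step.

Step 12
Reactants: 20 2-(benzyloxy)-4,5-dimethoxybenzaldehyde
Product: 22 [2-(benzyloxy)-4,5-dimethoxyphenyl]acetaldehyde, via methyl enol ether 21 (not isolated)
Conditions: Ph3P(CH2OMe)Cl, KOtBu, THF, 0 °C to rt; then 2 M HCl, THF, rt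
Reagents that add atoms: (methoxymethyl)triphenylphosphonium chloride, COC[P+](c1ccccc1)(c1ccccc1)c1ccccc1.[Cl-]
Why: Wittig reaction with the methoxymethylene ylide and acid hydrolysis of enol ether 21 (one-carbon homologation of an aldehyde); the enolisable arylacetaldehyde is used directly.

Step 13
Reactants: 18 5-(benzyloxy)-2-[{2-[(3R)-7-(benzyloxy)-3,4-dihydro-2H-chromen-3-yl]-4-hydroxy-6-methoxyphenyl}(hydroxy)methyl]phenol; 22 [2-(benzyloxy)-4,5-dimethoxyphenyl]acetaldehyde
Product: 24 (3R,4S)-7-(benzyloxy)-3-[2-(benzyloxy)-4,5-dimethoxyphenyl]-4-{2-[(3R)-7-(benzyloxy)-3,4-dihydro-2H-chromen-3-yl]-4-hydroxy-6-methoxyphenyl}-3,4-dihydro-2H-chromen-2-ol (both C2 epimers), via quinone methide 23 (not isolated)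
Conditions: (R)-2-[diphenyl(trimethylsilyloxy)methyl]pyrrolidine (20 mol %), PhCO2H (20 mol %), CH2Cl2, 0 °C to rt
Reagents that add atoms: none
Why: Amine-catalysed formal [4+2] annulation of an aldehyde with a quinone methide: the weak acid ionises the doubly benzylic, donor-stabilised carbinol to 23, the (E)-enamine of 22 adds to its exocyclic carbon (Michael addition) and the phenol closes the hemiacetal. The silyloxydiphenylmethyl group of the (R)-catalyst shields one enamine face and fixes C3 as R; the synclinal approach of the two π systems places the two aryl groups anti and fixes C4 as S, and the trans lactol is also the thermodynamic product. C3' is remote and should have little influence.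

Step 14
Reactants: 24 (3R,4S)-7-(benzyloxy)-3-[2-(benzyloxy)-4,5-dimethoxyphenyl]-4-{2-[(3R)-7-(benzyloxy)-3,4-dihydro-2H-chromen-3-yl]-4-hydroxy-6-methoxyphenyl}-3,4-dihydro-2H-chromen-2-ol
Product: 25 4-{(3R,4S)-7-(benzyloxy)-3-[2-(benzyloxy)-4,5-dimethoxyphenyl]-3,4-dihydro-2H-chromen-4-yl}-3-[(3R)-7-(benzyloxy)-3,4-dihydro-2H-chromen-3-yl]-5-methoxyphenol
Conditions: Et3SiH, CF3CO2H, CH2Cl2, −40 to 0 °C
Reagents that add atoms: none
Why: Ionic reduction of a lactol: acid generates the cyclic oxocarbenium ion at C2, which the silane captures; C4 is not touched, and any reversible enol ether formation can only return the more stable trans isomer at C3.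

Step 15
Reactants: 25 4-{(3R,4S)-7-(benzyloxy)-3-[2-(benzyloxy)-4,5-dimethoxyphenyl]-3,4-dihydro-2H-chromen-4-yl}-3-[(3R)-7-(benzyloxy)-3,4-dihydro-2H-chromen-3-yl]-5-methoxyphenol
Product: 26 (3R,4S)-4-{4-hydroxy-2-methoxy-6-[(3R)-7-hydroxy-3,4-dihydro-2H-chromen-3-yl]phenyl}-3-(2-hydroxy-4,5-dimethoxyphenyl)-3,4-dihydro-2H-chromen-7-ol
Conditions: H2 (1 atm), Pd/C, EtOAc/MeOH, rt
Reagents that add atoms: none
Why: Hydrogenolysis of the three benzyl ethers over palladium; the chroman C–O bonds are not benzylic and the C4–H and C4–D1 bonds are inert under these neutral conditions, so all three stereocentres are kept.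

## Compound list

1 | 4-(benzyloxy)-2-hydroxybenzaldehyde | O=Cc1ccc(OCc2ccccc2)cc1O | starting material
2 | acrolein (prop-2-enal) | C=CC=O | starting material
3 | 7-(benzyloxy)-2H-chromene-3-carbaldehyde | O=CC1=Cc2ccc(OCc3ccccc3)cc2OC1 | intermediate
4 | 7-(benzyloxy)-3-(2,2-dibromoethenyl)-2H-chromene | BrC(Br)=CC1=Cc2ccc(OCc3ccccc3)cc2OC1 | intermediate
5 | 4-(benzyloxy)-2-(methoxymethoxy)benzaldehyde | COCOc1cc(OCc2ccccc2)ccc1C=O | intermediate
6 | lithium [7-(benzyloxy)-2H-chromen-3-yl]ethynide | [Li]C#CC1=Cc2ccc(OCc3ccccc3)cc2OC1 | intermediate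
7 | 1-[4-(benzyloxy)-2-(methoxymethoxy)phenyl]-3-[7-(benzyloxy)-2H-chromen-3-yl]prop-2-yn-1-ol (racemic) | COCOc1cc(OCc2ccccc2)ccc1C(O)C#CC1=Cc2ccc(OCc3ccccc3)cc2OC1 | intermediate
8 | 1-[4-(benzyloxy)-2-(methoxymethoxy)phenyl]-3-[7-(benzyloxy)-2H-chromen-3-yl]prop-2-yn-1-one | COCOc1cc(OCc2ccccc2)ccc1C(=O)C#CC1=Cc2ccc(OCc3ccccc3)cc2OC1 | intermediate
9 | 1,1-dimethoxyethene | C=C(OC)OC | starting material
10 | acetyl chloride | CC(Cl)=O | starting material
11 | 4,4-dimethoxybut-3-en-2-one | CC(=O)C=C(OC)OC | intermediate
12 | lithium 4,4-dimethoxybuta-1,3-dien-2-olate | [Li]OC(=C)C=C(OC)OC | intermediate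
13 | [(4,4-dimethoxybuta-1,3-dien-2-yl)oxy]trimethylsilane | C=C(O[Si](C)(C)C)C=C(OC)OC | intermediate
14 | [4-(benzyloxy)-2-(methoxymethoxy)phenyl]{2-[7-(benzyloxy)-2H-chromen-3-yl]-6,6-dimethoxy-4-[(trimethylsilyl)oxy]cyclohexa-1,4-dien-1-yl}methanone | COC1(OC)C=C(O[Si](C)(C)C)CC(=C1C(=O)c1ccc(OCc2ccccc2)cc1OCOC)C1=Cc2ccc(OCc3ccccc3)cc2OC1 | intermediate
15 | [4-(benzyloxy)-2-(methoxymethoxy)phenyl]{2-[7-(benzyloxy)-2H-chromen-3-yl]-6-methoxy-4-[(trimethylsilyl)oxy]phenyl}methanone | COCOc1cc(OCc2ccccc2)ccc1C(=O)c1c(OC)cc(O[Si](C)(C)C)cc1C1=Cc2ccc(OCc3ccccc3)cc2OC1 | intermediate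
16 | [4-(benzyloxy)-2-hydroxyphenyl]{2-[7-(benzyloxy)-2H-chromen-3-yl]-4-hydroxy-6-methoxyphenyl}methanone | O=C(c1ccc(OCc2ccccc2)cc1O)c1c(OC)cc(O)cc1C1=Cc2ccc(OCc3ccccc3)cc2OC1 | intermediate
17 | [4-(benzyloxy)-2-hydroxyphenyl]{2-[(3R)-7-(benzyloxy)-3,4-dihydro-2H-chromen-3-yl]-4-hydroxy-6-methoxyphenyl}methanone | O=C(c1ccc(OCc2ccccc2)cc1O)c1c(OC)cc(O)cc1[C@@H]1COc2cc(OCc3ccccc3)ccc2C1 | intermediate
18 | 5-(benzyloxy)-2-[{2-[(3R)-7-(benzyloxy)-3,4-dihydro-2H-chromen-3-yl]-4-hydroxy-6-methoxyphenyl}(hydroxy)methyl]phenol (both carbinol epimers) | OC(c1ccc(OCc2ccccc2)cc1O)c1c(OC)cc(O)cc1[C@@H]1COc2cc(OCc3ccccc3)ccc2C1 | intermediate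
19 | 2-hydroxy-4,5-dimethoxybenzaldehyde | COc1cc(O)c(C=O)cc1OC | starting material
20 | 2-(benzyloxy)-4,5-dimethoxybenzaldehyde | COc1cc(OCc2ccccc2)c(C=O)cc1OC | intermediate
21 | 1-(benzyloxy)-4,5-dimethoxy-2-(2-methoxyethenyl)benzene (E/Z) | COC=Cc1cc(OC)c(OC)cc1OCc1ccccc1 | intermediate
22 | [2-(benzyloxy)-4,5-dimethoxyphenyl]acetaldehyde | O=CCc1cc(OC)c(OC)cc1OCc1ccccc1 | intermediate
23 | 3-(benzyloxy)-6-({2-[(3R)-7-(benzyloxy)-3,4-dihydro-2H-chromen-3-yl]-4-hydroxy-6-methoxyphenyl}methylidene)cyclohexa-2,4-dien-1-one | O=C1C=C(OCc2ccccc2)C=CC1=Cc1c(OC)cc(O)cc1[C@@H]1COc2cc(OCc3ccccc3)ccc2C1 | intermediate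
24 | (3R,4S)-7-(benzyloxy)-3-[2-(benzyloxy)-4,5-dimethoxyphenyl]-4-{2-[(3R)-7-(benzyloxy)-3,4-dihydro-2H-chromen-3-yl]-4-hydroxy-6-methoxyphenyl}-3,4-dihydro-2H-chromen-2-ol (both C2 epimers) | COc1cc(OCc2ccccc2)c([C@@H]2C(O)Oc3cc(OCc4ccccc4)ccc3[C@H]2c2c(OC)cc(O)cc2[C@@H]2COc3cc(OCc4ccccc4)ccc3C2)cc1OC | intermediate
25 | 4-{(3R,4S)-7-(benzyloxy)-3-[2-(benzyloxy)-4,5-dimethoxyphenyl]-3,4-dihydro-2H-chromen-4-yl}-3-[(3R)-7-(benzyloxy)-3,4-dihydro-2H-chromen-3-yl]-5-methoxyphenol | COc1cc(OCc2ccccc2)c([C@@H]2COc3cc(OCc4ccccc4)ccc3[C@H]2c2c(OC)cc(O)cc2[C@@H]2COc3cc(OCc4ccccc4)ccc3C2)cc1OC | intermediate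
26 | (3R,4S)-4-{4-hydroxy-2-methoxy-6-[(3R)-7-hydroxy-3,4-dihydro-2H-chromen-3-yl]phenyl}-3-(2-hydroxy-4,5-dimethoxyphenyl)-3,4-dihydro-2H-chromen-7-ol | COc1cc(O)c([C@@H]2COc3cc(O)ccc3[C@H]2c2c(OC)cc(O)cc2[C@@H]2COc3cc(O)ccc3C2)cc1OC | target

## Step count and risks

Total step count: 15. Longest linear sequence: 10 steps (steps 1, 2, 4, 5, 8, 9, 10, 13, 14, 15, from 1 and 2).

Step 8 (key step). The most likely failure is insufficient dienophilicity. The carbonyl group of 8 is deactivated by its 2,4-dioxygenated aryl ring and by the donor chromene at the other end of the alkyne, and both alkyne carbons are hindered, so the diene may decompose or lose its silyl group before it cycloadds. A second possibility is acid-induced oligomerisation of the chromene during the hydrolytic work-up. Fallback, setting out from 4 and coming back at 17: 4 is converted with n-BuLi into acetylide 6, which is quenched with CO2 to give 3-[7-(benzyloxy)-2H-chromen-3-yl]prop-2-ynoic acid F1. Esterification with commercial 3-(benzyloxy)phenol F2 (carbodiimide, DMAP) gives the aryl ynoate F3, a less hindered and more electrophilic dienophile of the class best precedented for this diene. Cycloaddition with 13 and a brief mild acidic work-up give the aryl benzoate F4, and the hydrogenation of step 9 gives the chroman ester F5. A Fries rearrangement (BF3·OEt2, 1,2-dichloroethane, 60 °C) then moves the acyl group to the carbon ortho to the phenolic oxygen and para to the benzyloxy group, which is 17. The diaryl ketone is thus made after the ring, and the chromene is gone before any Lewis acid is used.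

Step 9. The most likely failure is slow turnover or poor facial discrimination. The aroyl group on D1 crowds the alkene, and the chelating 2-hydroxybenzophenone and the free phenol can bind the cationic metal. Fallback, setting out from 16 and coming back at 25: 16 is hydrogenated with the achiral catalyst [Ir(cod)(PCy3)(py)]PF6 to racemic ketone F6. F6 is carried through the conditions of step 10 (carbinol F7, epimeric at C3'), step 13 (lactol F8, in which the amine catalyst fixes C3 and C4 irrespective of C3') and step 14. This gives 25 together with its C3' epimer F9; the two are diastereomers and are separated by chromatography or crystallisation. The catalyst-controlled stereocentres of ring B thus serve to resolve C3'.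

Step 13. The most likely failure is loss of catalyst control. The exocyclic carbon of 23 carries a 2,6-disubstituted aryl group, which slows the enamine addition, so self-aldol condensation of 22, oligomerisation of 23 and an uncatalysed background addition can compete and lower both facial and trans selectivity. Fallback, setting out from 18 and 21 and coming back at 25: the enol ether 21 is isolated before hydrolysis and its (E)-isomer is used, and the catalyst is moved from the nucleophile to the electrophile. A chiral phosphoric acid (3,3'-bis(2,4,6-triisopropylphenyl)-1,1'-binaphthyl-2,2'-diyl hydrogen phosphate, 10 mol %, toluene, 0 °C, in the enantiomer that gives the (3R,4S) series) binds 23 as a hydrogen-bonded ion pair. The enol ether, which cannot self-condense, adds in an inverse-demand hetero-Diels–Alder reaction to give the 2-methoxy acetal F10, which is reduced under the conditions of step 14 to 25.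

Step 10. The most likely failure is over-reduction or decomposition. Loss of the aluminium-bound benzylic oxygen from the electron-rich carbinolate gives a quinone methide that takes up a second hydride, and 18 may oligomerise on work-up or storage. Fallback, setting out from 17 and coming back at 24: 17 is reduced with NaBH4 in EtOH at 0 °C and the crude carbinol is treated at once with 4-methylbenzenesulfinic acid in CH2Cl2 to give the crystalline sulfone F11, a bench-stable precursor of 23. In the annulation, F11 replaces 18: NaHCO3 releases 23 by elimination of sulfinate under non-acidic conditions in the presence of 22 and the amine catalyst, and 24 is formed as in step 13.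

## Further compounds

F1 | step 8 | 3-[7-(benzyloxy)-2H-chromen-3-yl]prop-2-ynoic acid | OC(=O)C#CC1=Cc2ccc(OCc3ccccc3)cc2OC1
F2 | step 8 | 3-(benzyloxy)phenol (commercial) | Oc1cccc(OCc2ccccc2)c1
F3 | step 8 | 3-(benzyloxy)phenyl 3-[7-(benzyloxy)-2H-chromen-3-yl]prop-2-ynoate | O=C(Oc1cccc(OCc2ccccc2)c1)C#CC1=Cc2ccc(OCc3ccccc3)cc2OC1
F4 | step 8 | 3-(benzyloxy)phenyl 2-[7-(benzyloxy)-2H-chromen-3-yl]-4-hydroxy-6-methoxybenzoate | COc1cc(O)cc(C2=Cc3ccc(OCc4ccccc4)cc3OC2)c1C(=O)Oc1cccc(OCc2ccccc2)c1
F5 | step 8 | 3-(benzyloxy)phenyl 2-[(3R)-7-(benzyloxy)-3,4-dihydro-2H-chromen-3-yl]-4-hydroxy-6-methoxybenzoate | COc1cc(O)cc([C@@H]2COc3cc(OCc4ccccc4)ccc3C2)c1C(=O)Oc1cccc(OCc2ccccc2)c1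
F6 | step 9 | [4-(benzyloxy)-2-hydroxyphenyl]{2-[7-(benzyloxy)-3,4-dihydro-2H-chromen-3-yl]-4-hydroxy-6-methoxyphenyl}methanone (racemic) | O=C(c1ccc(OCc2ccccc2)cc1O)c1c(OC)cc(O)cc1C1COc2cc(OCc3ccccc3)ccc2C1
F7 | step 9 | 5-(benzyloxy)-2-[{2-[7-(benzyloxy)-3,4-dihydro-2H-chromen-3-yl]-4-hydroxy-6-methoxyphenyl}(hydroxy)methyl]phenol (all stereoisomers) | OC(c1ccc(OCc2ccccc2)cc1O)c1c(OC)cc(O)cc1C1COc2cc(OCc3ccccc3)ccc2C1
F8 | step 9 | (3R,4S)-7-(benzyloxy)-3-[2-(benzyloxy)-4,5-dimethoxyphenyl]-4-{2-[7-(benzyloxy)-3,4-dihydro-2H-chromen-3-yl]-4-hydroxy-6-methoxyphenyl}-3,4-dihydro-2H-chromen-2-ol (both C3' epimers) | COc1cc(OCc2ccccc2)c([C@@H]2C(O)Oc3cc(OCc4ccccc4)ccc3[C@H]2c2c(OC)cc(O)cc2C2COc3cc(OCc4ccccc4)ccc3C2)cc1OC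
F9 | step 9 | 4-{(3R,4S)-7-(benzyloxy)-3-[2-(benzyloxy)-4,5-dimethoxyphenyl]-3,4-dihydro-2H-chromen-4-yl}-3-[(3S)-7-(benzyloxy)-3,4-dihydro-2H-chromen-3-yl]-5-methoxyphenol | COc1cc(OCc2ccccc2)c([C@@H]2COc3cc(OCc4ccccc4)ccc3[C@H]2c2c(OC)cc(O)cc2[C@H]2COc3cc(OCc4ccccc4)ccc3C2)cc1OC
F10 | step 13 | 4-{(3R,4S)-7-(benzyloxy)-3-[2-(benzyloxy)-4,5-dimethoxyphenyl]-2-methoxy-3,4-dihydro-2H-chromen-4-yl}-3-[(3R)-7-(benzyloxy)-3,4-dihydro-2H-chromen-3-yl]-5-methoxyphenol | COc1cc(OCc2ccccc2)c([C@@H]2C(OC)Oc3cc(OCc4ccccc4)ccc3[C@H]2c2c(OC)cc(O)cc2[C@@H]2COc3cc(OCc4ccccc4)ccc3C2)cc1OC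
F11 | step 10 | 5-(benzyloxy)-2-[{2-[(3R)-7-(benzyloxy)-3,4-dihydro-2H-chromen-3-yl]-4-hydroxy-6-methoxyphenyl}(4-methylbenzenesulfonyl)methyl]phenol | Cc1ccc(cc1)S(=O)(=O)C(c1ccc(OCc2ccccc2)cc1O)c1c(OC)cc(O)cc1[C@@H]1COc2cc(OCc3ccccc3)ccc2C1
A1 | alternative 1 | (6aR,11aR)-3-(benzyloxy)-8,9-dimethoxypterocarpan | COc1cc2c(cc1OC)[C@@H]1COc3cc(OCc4ccccc4)ccc3[C@@H]1O2
A2 | alternative 1 | 3-[(3R)-7-(benzyloxy)-3,4-dihydro-2H-chromen-3-yl]-5-methoxyphenol | COc1cc(O)cc(c1)[C@@H]1COc2cc(OCc3ccccc3)ccc2C1
A3 | alternative 2 | 4-(benzyloxy)-2-methoxy-6-(trimethylsilyl)phenyl trifluoromethanesulfonate | COc1cc(OCc2ccccc2)cc([Si](C)(C)C)c1OS(=O)(=O)C(F)(F)F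
A4 | alternative 2 | 7-(benzyloxy)-3-[4-(benzyloxy)-2-(methoxymethoxy)benzoyl]-2,3-dihydro-4H-chromen-4-one | COCOc1cc(OCc2ccccc2)ccc1C(=O)C1COc2cc(OCc3ccccc3)ccc2C1=O
A5 | alternative 2 | 7-(benzyloxy)-3-{5-(benzyloxy)-2-[4-(benzyloxy)-2-(methoxymethoxy)benzoyl]-3-methoxyphenyl}-2,3-dihydro-4H-chromen-4-one | COCOc1cc(OCc2ccccc2)ccc1C(=O)c1c(OC)cc(OCc2ccccc2)cc1C1COc2cc(OCc3ccccc3)ccc2C1=O
A6 | alternative 3 | 7-(benzyloxy)-3-[2-(benzyloxy)-4,5-dimethoxyphenyl]-2H-chromen-2-one | COc1cc(OCc2ccccc2)c(cc1OC)C1=Cc2ccc(OCc3ccccc3)cc2OC1=O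
A7 | alternative 3 | {4-(benzyloxy)-2-[(3R)-7-(benzyloxy)-3,4-dihydro-2H-chromen-3-yl]-6-methoxyphenyl}boronic acid | COc1cc(OCc2ccccc2)cc([C@@H]2COc3cc(OCc4ccccc4)ccc3C2)c1B(O)O
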